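The trans-decalin is disconnected across C4–C5 and C9–C10 to an acyclic, geranylacetone-derived 2-methyl-3-oxo ester. A Mn(OAc)3/Cu(OAc)2 oxidative radical bicyclization closes ring A through the C4–C5 bond and ring B through C9–C10 in one operation, sets C4, C5, C9 and C10, and ends in the C8 exocyclic methylene. It exploits the quaternary C4 of ring A: its oxygenated carbon C19 is carried as an ester that, together with a temporary C3 ketone, makes C4 oxidizable to a radical, and an 8-phenylmenthyl ester fixes the absolute sense. Afterwards the C3 oxygen is removed, C19 is acylated, and the side-chain ketone becomes the diene.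

Key step: step 6

Numbering: labdane numbering is used (ring A = C1–C5, C10; ring B = C5–C10; C17 = methylene carbon on C8; C18 = methyl and C19 = oxygenated carbon on C4; C20 = methyl on C10; side chain C11–C16).

Remark: (E)-geranylacetone and (1S,2R,5S)-8-phenylmenthol are taken as commercial. The sense of induction in step 6 is assigned from the aryl-shielding model of 8-phenylmenthyl esters, in which the (1R,2S,5R)-ester should lead to the 10β-methyl series, so the (1S,2R,5S)-alcohol is used. If the sense proved opposite, the enantiomeric alcohol would be used with no other change.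

**Step 1**
Reactants: 1 (E)-geranylacetone
Product: 2 geranylacetone ethylene ketal
Conditions: ethylene glycol, PPTS (cat.), benzene, reflux, Dean–Stark
Reagents that add atoms: ethylene glycol OCCO
Why: Acid-catalysed ketalization with azeotropic removal of water protects the methyl ketone against the later dianion, hydride and radical steps, and the weak acid leaves the trisubstituted alkenes untouched.

**Step 2**
Reactants: 2 geranylacetone ethylene ketal
Product: 3 (2E,6E)-allylic alcohol
Conditions: SeO2 (0.3 equiv), t-BuOOH (3 equiv), salicylic acid (0.1 equiv), CH2Cl2, 0 °C to rt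
Reagents that add atoms: selenium dioxide O=[Se]=O (oxygen donor), tert-butyl hydroperoxide CC(C)(C)OO (terminal oxidant)
Why: Riley allylic oxidation (ene reaction, then [2,3]-sigmatropic shift) should attack the more electron-rich terminal isopropylidene group and give the (E)-configured primary allylic alcohol.

**Step 3**
Reactants: 3 (2E,6E)-allylic alcohol
Product: 4 (E,E)-allylic bromide
Conditions: CBr4, PPh3, CH2Cl2, −20 to 0 °C
Reagents that add atoms: carbon tetrabromide BrC(Br)(Br)Br
Why: The Appel reaction should convert the primary allylic alcohol into the bromide under near-neutral conditions without allylic transposition or loss of the ketal.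

**Step 4**
Reactants: 5 (1S,2R,5S)-8-phenylmenthol, 6 ethyl 2-methyl-3-oxobutanoate
Product: 7 (1S,2R,5S)-8-phenylmenthyl 2-methyl-3-oxobutanoate
Conditions: DMAP (0.3 equiv), toluene, reflux, ethanol distilled off
Reagents that add atoms: none
Why: DMAP-catalysed transesterification of a β-keto ester runs through an acylketene and so tolerates the hindered secondary alcohol, and the C2 center may stay a mixture because it becomes planar in steps 5 and 6.

**Step 5**
Reactants: 7 (1S,2R,5S)-8-phenylmenthyl 2-methyl-3-oxobutanoate, 4 (E,E)-allylic bromide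
Product: 9 acyclic keto ester, via dianion 8 (not isolated)
Conditions: NaH (1.1 equiv), THF, 0 °C; n-BuLi (1.05 equiv), 0 °C; then 4, 0 °C to rt; then aq NH4Cl
Reagents that add atoms: none
Why: In this β-keto ester dianion alkylation the more basic terminal carbanion of 8 should displace the primary allylic bromide by SN2 substitution with retention of the (E)-alkene geometry.

**Step 6**
Reactants: 9 acyclic keto ester
Product: 13 bicyclic keto ester, via C4 radical 10 (not isolated), via monocyclic C10 radical 11 (not isolated), via bicyclic C8 radical 12 (not isolated)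
Conditions: Mn(OAc)3·2H2O (2.2 equiv), Cu(OAc)2·H2O (1.0 equiv), KOAc (2 equiv), degassed AcOH, rt
Reagents that add atoms: none
Why: Mn(OAc)3 (trivalent manganese) should oxidize the enol of the 2-methyl β-keto ester to C4 radical 10, which adds 6-endo-trig to C5 of the (E)-C5=C10 alkene and closes ring A to give tertiary radical 11; this adds 6-endo-trig to C9 of the (E)-C8=C9 alkene and closes ring B to give tertiary radical 12, which Cu(OAc)2 (divalent copper) oxidizes through an alkylcopper species that loses a C17 hydrogen to leave the exocyclic alkene. The closest known reaction type is the manganese triacetate oxidative free-radical polycyclization of α-substituted β-keto esters bearing a chiral ester auxiliary. Both closures should pass through a chair–chair transition state, so the (E)-geometries set the trans ring fusion (C5–H anti to the C10 methyl) and the equatorial C9 side chain, and the radical should react in the conformer with the ketone oxygen cis to the C4 methyl, which places the ester axial and cis to the C10 methyl. The absolute configuration is controlled by the auxiliary, whose phenyl ring should stack over one face of the planar C4 radical so that C5 bonds to the other face. The step needs 6-endo rather than 5-exo closure (secured by the methyl-bearing proximal alkene carbons C10 and C8), oxidation rather than hydrogen abstraction at C8 (secured by Cu(OAc)2) and no re-oxidation of the product (secured by the quaternary C4). The minor diastereomer and any endocyclic alkene isomers are to be removed by chromatography while the auxiliary is still attached.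

**Step 7**
Reactants: 13 bicyclic keto ester
Product: 14 3,19-diol
Conditions: LiAlH4 (4 equiv), THF, 0 °C to reflux; Fieser work-up
Reagents that add atoms: none
Why: LiAlH4 should reduce the ketone and the hindered ester in one operation and release the auxiliary, with hydride adding to C3 from the axial direction, away from the axial C4 substituent, to give the equatorial alcohol (a center removed in step 9).

**Step 8**
Reactants: 14 3,19-diol
Product: 15 cyclic thionocarbonate
Conditions: 1,1'-thiocarbonyldiimidazole (1.5 equiv), DMAP (cat.), toluene, 90 °C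
Reagents that add atoms: 1,1'-thiocarbonyldiimidazole S=C(n1ccnc1)n1ccnc1
Why: Thiocarbonyl transfer to the 1,3-diol should close the six-membered cyclic thionocarbonate because the equatorial C3–O and the axial C19–O bonds are gauche.

**Step 9**
Reactants: 15 cyclic thionocarbonate
Product: 17 C19 alcohol, via stannyl thiocarbonate 16 (not isolated)
Conditions: Bu3SnH (2 equiv), AIBN (0.2 equiv), toluene, reflux; then NaOH, THF/MeOH/H2O, rt
Reagents that add atoms: none
Why: In this Barton–McCombie-type deoxygenation the stannyl radical adds to sulfur, the adduct should fragment on the side that breaks the secondary C3–O bond in preference to the primary C19–O bond, hydrogen transfer from Bu3SnH gives 16, and hydroxide cleaves its thiocarbonate to the primary alcohol.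

**Step 10**
Reactants: 18 (E)-p-coumaric acid
Product: 20 (E)-4-(tert-butyldimethylsilyloxy)cinnamic acid, via bis-silyl derivative 19 (not isolated)
Conditions: TBSCl (2.3 equiv), imidazole (5 equiv), DMF, rt; then THF/H2O/AcOH (cat.), rt
Reagents that add atoms: tert-butyldimethylsilyl chloride CC(C)(C)[Si](C)(C)Cl
Why: Silylation of both acidic groups followed by selective hydrolysis of the far more labile silyl ester should leave the aryl silyl ether and the free acid.

**Step 11**
Reactants: 17 C19 alcohol, 20 (E)-4-(tert-butyldimethylsilyloxy)cinnamic acid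
Product: 21 silyl-protected coumarate ketal
Conditions: DCC (1.5 equiv), DMAP (0.5 equiv), CH2Cl2, rt
Reagents that add atoms: none
Why: Steglich esterification through the N-acylpyridinium ion should acylate the neopentyl primary alcohol without touching the (E)-alkene of the acid.

**Step 12**
Reactants: 21 silyl-protected coumarate ketal
Product: 22 methyl ketone
Conditions: PPTS (0.2 equiv), acetone/H2O (10:1), 50 °C
Reagents that add atoms: water O
Why: Mild acid-catalysed ketal hydrolysis should free the methyl ketone without isomerizing the exocyclic alkene or cleaving the aryl silyl ether.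

**Step 13**
Reactants: 22 methyl ketone
Product: 24 enol triflate, via potassium enolate 23 (not isolated)
Conditions: KN(SiMe3)2 (1.1 equiv), THF, −78 °C; then PhNTf2 (1.2 equiv), −78 to 0 °C; then aq NH4Cl
Reagents that add atoms: N-phenylbis(trifluoromethanesulfonimide) O=S(=O)(N(c1ccccc1)S(=O)(=O)C(F)(F)F)C(F)(F)F
Why: Kinetic deprotonation by the hindered base at −78 °C should occur at the methyl group, and O-sulfonylation of enolate 23 then gives the terminal enol triflate, the cinnamate having no acidic α-hydrogen.

**Step 14**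
Reactants: 24 enol triflate
Product: 25 silyl-protected target
Conditions: tributyl(vinyl)stannane (1.3 equiv), Pd(PPh3)4 (5 mol %), LiCl (3 equiv), THF, 65 °C
Reagents that add atoms: tributyl(vinyl)stannane C=C[Sn](CCCC)(CCCC)CCCC
Why: Stille coupling (oxidative addition of the enol triflate to zerovalent palladium, chloride-assisted transmetalation, reductive elimination) should join the vinyl group to C13 and create the 2-substituted 1,3-diene under neutral conditions.

**Step 15**
Reactants: 25 silyl-protected target
Product: 26 CNP0131099.1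
Conditions: Bu4NF (1.1 equiv), AcOH (1.2 equiv), THF, 0 °C
Reagents that add atoms: none
Why: Fluoride should cleave the aryl silyl ether, and the AcOH buffer should keep the phenoxide and fluoride from attacking the cinnamate ester.

**Compound list**

1 | (5E)-6,10-dimethylundeca-5,9-dien-2-one, (E)-geranylacetone | CC(C)=CCC/C(C)=C/CCC(C)=O | starting material
2 | 2-[(3E)-4,8-dimethylnona-3,7-dien-1-yl]-2-methyl-1,3-dioxolane | CC(C)=CCC/C(C)=C/CCC1(C)OCCO1 | intermediate
3 | (2E,6E)-2,6-dimethyl-9-(2-methyl-1,3-dioxolan-2-yl)nona-2,6-dien-1-ol | OC/C(C)=C/CC/C(C)=C/CCC1(C)OCCO1 | intermediate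
4 | 2-[(3E,7E)-9-bromo-4,8-dimethylnona-3,7-dien-1-yl]-2-methyl-1,3-dioxolane | BrC/C(C)=C/CC/C(C)=C/CCC1(C)OCCO1 | intermediate
5 | (1S,2R,5S)-5-methyl-2-(2-phenylpropan-2-yl)cyclohexan-1-ol, (+)-8-phenylmenthol | O[C@H]1C[C@@H](C)CC[C@@H]1C(C)(C)c2ccccc2 | starting material
6 | ethyl 2-methyl-3-oxobutanoate | CCOC(=O)C(C)C(C)=O | starting material
7 | (1S,2R,5S)-8-phenylmenthyl 2-methyl-3-oxobutanoate (mixture at C2) | CC(=O)C(C)C(=O)O[C@H]1C[C@@H](C)CC[C@@H]1C(C)(C)c2ccccc2 | intermediate
8 | sodium lithium dianion of 7 (α- and terminal carbanion) | [Na+].[Li+].[CH2-]C(=O)[C-](C)C(=O)O[C@H]1C[C@@H](C)CC[C@@H]1C(C)(C)c2ccccc2 | intermediate (not isolated)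
9 | (1S,2R,5S)-8-phenylmenthyl (6E,10E)-2,6,10-trimethyl-13-(2-methyl-1,3-dioxolan-2-yl)-3-oxotrideca-6,10-dienoate | CC1(CC/C=C(C)/CC/C=C(C)/CCC(=O)C(C)C(=O)O[C@H]2C[C@@H](C)CC[C@@H]2C(C)(C)c3ccccc3)OCCO1 | intermediate
10 | C4 radical of 9 (radical carbon between the ketone and the ester) | CC1(CC/C=C(C)/CC/C=C(C)/CCC(=O)[C](C)C(=O)O[C@H]2C[C@@H](C)CC[C@@H]2C(C)(C)c3ccccc3)OCCO1 | intermediate (not isolated)
11 | monocyclic radical: ring A closed, tertiary radical at C10, C4 ester and C5–H set as in 13 | CC1(CC/C=C(C)/CC[C@@H]2[C@](C)(C(=O)O[C@H]3C[C@@H](C)CC[C@@H]3C(C)(C)c4ccccc4)C(=O)CC[C]2C)OCCO1 | intermediate (not isolated)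
12 | bicyclic radical: trans-decalin closed, tertiary radical at C8 bearing the C17 methyl | CC3(OCCO3)CC[C@@H]1[C](C)CC[C@@H]2[C@](C)(C(=O)O[C@H]4C[C@@H](C)CC[C@@H]4C(C)(C)c5ccccc5)C(=O)CC[C@@]12C | intermediate (not isolated)
13 | bicyclic keto ester: trans-decalin, 3-oxo, 4-methyl equatorial, axial C19 (1S,2R,5S)-8-phenylmenthyl ester cis to the C10 methyl, 8-methylene, equatorial C9 2-(2-methyl-1,3-dioxolan-2-yl)ethyl chain cis to the C10 methyl, 5-H trans to the C10 methyl | CC3(OCCO3)CC[C@@H]1C(=C)CC[C@@H]2[C@](C)(C(=O)O[C@H]4C[C@@H](C)CC[C@@H]4C(C)(C)c5ccccc5)C(=O)CC[C@@]12C | intermediate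
14 | 3,19-diol: as 13 with equatorial 3-OH and axial 4-CH2OH | CC3(OCCO3)CC[C@@H]1C(=C)CC[C@@H]2[C@](C)(CO)[C@H](O)CC[C@@]12C | intermediate
15 | cyclic thionocarbonate bridging O3 and O19 (1,3-dioxane-2-thione fused at C3–C4) | CC3(OCCO3)CC[C@@H]1C(=C)CC[C@@H]2[C@]4(C)COC(=S)O[C@@H]4CC[C@@]12C | intermediate
16 | 3-deoxy C19 O-alkyl S-tributylstannyl thiocarbonate | CC3(OCCO3)CC[C@@H]1C(=C)CC[C@@H]2[C@](C)(COC(=O)S[Sn](CCCC)(CCCC)CCCC)CCC[C@@]12C | intermediate (not isolated)
17 | C19 alcohol: trans-decalin, 4-methyl equatorial, axial 4-CH2OH cis to the C10 methyl, 8-methylene, C9 ketal side chain | CC3(OCCO3)CC[C@@H]1C(=C)CC[C@@H]2[C@](C)(CO)CCC[C@@]12C | intermediate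
18 | (E)-3-(4-hydroxyphenyl)prop-2-enoic acid, p-coumaric acid | OC(=O)/C=C/c1ccc(O)cc1 | starting material
19 | tert-butyldimethylsilyl (E)-3-[4-(tert-butyldimethylsilyloxy)phenyl]prop-2-enoate | CC(C)(C)[Si](C)(C)OC(=O)/C=C/c1ccc(O[Si](C)(C)C(C)(C)C)cc1 | intermediate (not isolated)
20 | (E)-3-[4-(tert-butyldimethylsilyloxy)phenyl]prop-2-enoic acid | OC(=O)/C=C/c1ccc(O[Si](C)(C)C(C)(C)C)cc1 | intermediate
21 | C19 (E)-4-(tert-butyldimethylsilyloxy)cinnamate of 17 (ketal intact) | CC3(OCCO3)CC[C@@H]1C(=C)CC[C@@H]2[C@](C)(COC(=O)/C=C/c4ccc(O[Si](C)(C)C(C)(C)C)cc4)CCC[C@@]12C | intermediate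
22 | methyl ketone: as 21 with a 3-oxobutyl chain on C9 | CC(=O)CC[C@@H]1C(=C)CC[C@@H]2[C@](C)(COC(=O)/C=C/c3ccc(O[Si](C)(C)C(C)(C)C)cc3)CCC[C@@]12C | intermediate
23 | terminal potassium enolate of 22 | [K+].C=C([O-])CC[C@@H]1C(=C)CC[C@@H]2[C@](C)(COC(=O)/C=C/c3ccc(O[Si](C)(C)C(C)(C)C)cc3)CCC[C@@]12C | intermediate (not isolated)
24 | terminal enol triflate: C9 chain CH2CH2C(OTf)=CH2 | C=C(OS(=O)(=O)C(F)(F)F)CC[C@@H]1C(=C)CC[C@@H]2[C@](C)(COC(=O)/C=C/c3ccc(O[Si](C)(C)C(C)(C)C)cc3)CCC[C@@]12C | intermediate
25 | O-tert-butyldimethylsilyl ether of the target | C=CC(=C)CC[C@@H]1C(=C)CC[C@@H]2[C@](C)(COC(=O)/C=C/c3ccc(O[Si](C)(C)C(C)(C)C)cc3)CCC[C@@]12C | intermediate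
26 | CNP0131099.1, the C19 (E)-p-coumarate of the labda-8(17),13(16),14-trien-19-ol of the 10α-methyl series | C=CC(=C)CC[C@@H]1C(=C)CC[C@@H]2[C@](C)(COC(=O)/C=C/c3ccc(O)cc3)CCC[C@@]12C | target

**Count**

Total steps: 15. Longest linear sequence: 13 steps (steps 1–3, 5–9, 11–15, from geranylacetone).

**Steps most likely to fail**

Step 6. The auxiliary may discriminate only weakly, or in the reverse sense, between the two faces of the freely rotating C4 radical, and the final oxidation may give endocyclic alkene isomers. The fallback sets the absolute configuration by chelate control and creates the quaternary C4 afterwards. It sets out from bromide 4. (1R,2S,5R)-8-Phenylmenthol is heated with 2,2,6-trimethyl-4H-1,3-dioxin-4-one in xylene to give (1R,2S,5R)-8-phenylmenthyl 3-oxobutanoate F1. Its dianion (NaH, then n-BuLi) is alkylated with 4 to the α-unsubstituted acyclic keto ester F2. Mn(OAc)3·2H2O, Cu(OAc)2·H2O and Yb(OTf)3 in CF3CH2OH at 0 °C should cyclize the ytterbium-chelated radical, in which both carbonyl groups are locked syn under the phenyl ring, to the bicyclic β-keto ester F3. NaH and MeI then methylate C4 of its enolate on the face opposite the axial C10 methyl, which leaves the ester axial in the methylated keto ester F4. LiAlH4 reduction of F4 comes back to the route at diol 14.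

Step 9. The thionocarbonate may fragment toward the primary C19–O bond, or the thiocarbonyl may be reduced without C–O cleavage. The fallback removes the C3 oxygen before C19 is reduced, so that only one C–O bond can break. It sets out from keto ester 13. NaBH4 in MeOH/THF gives the equatorial hydroxy ester F5, PhOC(S)Cl with pyridine and DMAP gives the O-phenyl thionocarbonate F6, and Bu3SnH/AIBN (Barton–McCombie deoxygenation) gives the 3-deoxy ester F7. LiAlH4 reduction of F7 comes back to the route at alcohol 17.

Step 13. Deprotonation may compete at the C12 methylene, and the base or the enolate may attack the cinnamate or the aryl silyl ether. The fallback builds the diene before the cinnamate is attached. It sets out from alcohol 17. TBDPSCl and imidazole give the silyl ether F8, PPTS in aqueous acetone gives the methyl ketone F9, LiN(iPr)2 at −78 °C and then PhNTf2 give the enol triflate F10, Stille coupling with tributyl(vinyl)stannane (Pd(PPh3)4, LiCl) gives the diene silyl ether F11, and Bu4NF gives the diene alcohol F12. Esterification of F12 with acid 20 (DCC, DMAP) comes back to the route at silyl-protected target 25.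

**Further compounds**

F1 | step 6 | (1R,2S,5R)-8-phenylmenthyl 3-oxobutanoate | CC(=O)CC(=O)O[C@@H]1C[C@H](C)CC[C@H]1C(C)(C)c2ccccc2
F2 | step 6 | (1R,2S,5R)-8-phenylmenthyl (6E,10E)-6,10-dimethyl-13-(2-methyl-1,3-dioxolan-2-yl)-3-oxotrideca-6,10-dienoate | CC1(CC/C=C(C)/CC/C=C(C)/CCC(=O)CC(=O)O[C@@H]2C[C@H](C)CC[C@H]2C(C)(C)c3ccccc3)OCCO1
F3 | step 6 | bicyclic β-keto ester lacking the C4 methyl (keto/enol mixture, C4 unassigned), (1R,2S,5R)-8-phenylmenthyl ester | CC3(OCCO3)CC[C@@H]1C(=C)CC[C@@H]2C(C(=O)O[C@@H]4C[C@H](C)CC[C@H]4C(C)(C)c5ccccc5)C(=O)CC[C@@]12C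
F4 | step 6 | C4-methylated bicyclic keto ester with axial (1R,2S,5R)-8-phenylmenthyl ester | CC3(OCCO3)CC[C@@H]1C(=C)CC[C@@H]2[C@](C)(C(=O)O[C@@H]4C[C@H](C)CC[C@H]4C(C)(C)c5ccccc5)C(=O)CC[C@@]12C
F5 | step 9 | equatorial 3-hydroxy (1S,2R,5S)-8-phenylmenthyl ester | CC3(OCCO3)CC[C@@H]1C(=C)CC[C@@H]2[C@](C)(C(=O)O[C@H]4C[C@@H](C)CC[C@@H]4C(C)(C)c5ccccc5)[C@H](O)CC[C@@]12C
F6 | step 9 | 3-O-(phenoxythiocarbonyl) derivative of F5 | CC3(OCCO3)CC[C@@H]1C(=C)CC[C@@H]2[C@](C)(C(=O)O[C@H]4C[C@@H](C)CC[C@@H]4C(C)(C)c5ccccc5)[C@H](OC(=S)Oc6ccccc6)CC[C@@]12C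
F7 | step 9 | 3-deoxy (1S,2R,5S)-8-phenylmenthyl ester | CC3(OCCO3)CC[C@@H]1C(=C)CC[C@@H]2[C@](C)(C(=O)O[C@H]4C[C@@H](C)CC[C@@H]4C(C)(C)c5ccccc5)CCC[C@@]12C
F8 | step 13 | C19 tert-butyldiphenylsilyl ether of 17 | CC3(OCCO3)CC[C@@H]1C(=C)CC[C@@H]2[C@](C)(CO[Si](c4ccccc4)(c5ccccc5)C(C)(C)C)CCC[C@@]12C
F9 | step 13 | methyl ketone silyl ether | CC(=O)CC[C@@H]1C(=C)CC[C@@H]2[C@](C)(CO[Si](c3ccccc3)(c4ccccc4)C(C)(C)C)CCC[C@@]12C
F10 | step 13 | terminal enol triflate silyl ether | C=C(OS(=O)(=O)C(F)(F)F)CC[C@@H]1C(=C)CC[C@@H]2[C@](C)(CO[Si](c3ccccc3)(c4ccccc4)C(C)(C)C)CCC[C@@]12C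
F11 | step 13 | diene silyl ether | C=CC(=C)CC[C@@H]1C(=C)CC[C@@H]2[C@](C)(CO[Si](c3ccccc3)(c4ccccc4)C(C)(C)C)CCC[C@@]12C
F12 | step 13 | diene alcohol (labda-8(17),13(16),14-trien-19-ol of the 10α-methyl series) | C=CC(=C)CC[C@@H]1C(=C)CC[C@@H]2[C@](C)(CO)CCC[C@@]12C
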